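All runs were computed for an exercise; the scatter is artificial.

Follow Friday's flask on to 5.0 min and say how long its chains are.

- Friday's: D 20 mM (fed, over 40 s); Q 0.24 mol%; the very flask that is asked about, followed so far; the fed solution adds 0.20 times the starting volume
- flask: D 20 mM (fed, over 40 s); Q 0.24 mol%; time 5.0 min; the fed solution adds 0.20 times the starting volume

- Friday's (time / min: E / %, D / %): 0.333: 11.7, 38.2; 0.833: 19.7, 80.9; 1.50: 21.2, 78.4; 2.50: 21.1, 77.5

(standard deviation of a reading: 0.5 percentage points)

1. whether the average number of monomer units in a chain (living and dead chains, two that joined counted as one) reaches 200 by 5.0 min (yes / no)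
2. average number of monomer units in a chain (living and dead chains, two that joined counted as one) at 5.0 min

- every charge counts on the volume at the start, and the solution that is fed holds the whole dose
- the average divides the monomer in chains by the number of chains, living and dead together; two radicals that join make one chain
- the earlier runs do not show the number of chains; that part of a forecast is a guess
- percentages count the whole charge, also what has not yet gone in

In Friday's run E read 21.2 % at 1.50 min and 21.1 % at 2.50 min, flat within the scatter. D still read 77.5 %, more than E, so D had not stopped the growth, and I took the radicals from Q to be dead. I assumed that each Q gave two radicals and that these ended joined, which makes one chain per Q. So I divided E by Q: 21.1 % over 0.24 mol% is 87.9. This is units per Q, the monomer in chains for each Q charged. With one chain per Q, it is the number-average chain length. It lay below the length asked, so I expected the answer no.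

The forecast answered no and gave 95, above my 87.9, holding that “Q is used up early and the radicals die”.

The flask answered no and gave 91.1 at 5.0 min.

    Q → 2 G (k = 0.170 s⁻¹)
    D + G → Z + E (k = 5.90 × 10⁶ M⁻¹ s⁻¹)
    D + Z → E + Z, rate k3*[Z]*[D] (k = 2.00 × 10⁵ M⁻¹ s⁻¹)
    2 Z → J (k = 4.90 × 10⁷ M⁻¹ s⁻¹)
    D → X (k = 7.10 × 10⁻⁵ s⁻¹)

At 5.00 min this flask held Q at 0 % and J at 0.0400 mM, the same as the Q charged, which is 0.0400 mM on the fed volume. That is one J per Q. My 87.9 units per Q stood on one reading at 2.50 min and carries that reading's scatter. This flask's E of 21.9 % at 5.00 min over 0.24 mol% gave 91.3 units per Q. The neighbour flask took 0.41 mol% of Q, with the other charges as in the recipe. Its E of 26.8 % over that loading gave 65.4 units per Q. That neighbour flask reached a chain length of 65.2, shorter than this flask's 91.1.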